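**Plan**
Retrosynthetic cuts, in order: the three O–Si bonds; the C5–CH= bond of the stilbene (Heck); the CH2–OH bond (back to CH2–Hg); O1–C2 of the dihydrofuran (back to a cyclopropane C–C bond); the two cyclopropane bonds to the syringyl-bearing carbon (carbene plus styrene).
Enabling feature: C2, C3 and the exocyclic CH2 form a three-carbon unit with oxygen at both ends (O1 on C2, OH on CH2). This is what a 1,3-addition across one bond of a trans-1,2-diarylcyclopropane leaves behind, with ring A on C3 and the syringyl ring on C2.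
Forward order: the cyclopropane is made first from the ring A styrene and the syringyl diazo precursor; the ring A phenol is freed; mercury-triggered opening closes the dihydrofuran; C–Hg becomes C–OH; the resorcinol ring is attached last by Heck coupling, then desilylation.
Stereochemistry: a chiral cobalt porphyrin sets the (1S,2S)-cyclopropane, whose ring A carbon becomes C3 (S) unchanged; C2 (R) arises from it by inversion in the ring opening, giving the trans ring; the Heck reaction gives the E alkene.

Key step: step 7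

Assumption: the sense of induction of the cobalt porphyrin is assigned by analogy with simpler styrenes; the antipode of the catalyst that delivers the (1S,2S)-cyclopropane is the one used.

**Step 1**
Reactants: 1 5-bromo-2-hydroxy-3-methoxybenzaldehyde
Product: 2 5-bromo-3-methoxy-2-(methoxymethoxy)benzaldehyde
Conditions: MOMCl, iPr2NEt, CH2Cl2, 0 °C to rt
Reagents that add atoms: chloromethyl methyl ether, COCCl
Why: O-alkylation of the phenol to the methoxymethyl acetal masks the acidic OH for the ylide and carbonate steps with a group that can later be removed without fluoride or strong protic acid.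

**Step 2**
Reactants: 2 5-bromo-3-methoxy-2-(methoxymethoxy)benzaldehyde
Product: 3 5-bromo-1-ethenyl-3-methoxy-2-(methoxymethoxy)benzene
Conditions: Ph3PCH3Br, KOtBu, THF, 0 °C to rt
Reagents that add atoms: methyltriphenylphosphonium bromide, C[P+](c1ccccc1)(c1ccccc1)c1ccccc1.[Br-]
Why: Wittig methylenation of an aryl aldehyde, to which the aryl bromide and the acetal are inert; the new CH2 becomes the hydroxymethyl carbon of the target.

**Step 3**
Reactants: 4 syringaldehyde (4-hydroxy-3,5-dimethoxybenzaldehyde)
Product: 5 3,5-dimethoxy-4-(triisopropylsilyloxy)benzaldehyde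
Conditions: TIPSCl, imidazole, DMAP (cat.), DMF, 40 °C
Reagents that add atoms: chlorotri(propan-2-yl)silane, CC(C)[Si](Cl)(C(C)C)C(C)C
Why: Silylation of the phenol; the triisopropylsilyl ether, shielded by both ortho methoxy groups, is chosen because it should resist the carbonate/methanol of step 5 and still leave with fluoride at the end.

**Step 4**
Reactants: 5 3,5-dimethoxy-4-(triisopropylsilyloxy)benzaldehyde; 6 4-methylbenzenesulfonohydrazide
Product: 7 N'-[(E)-{3,5-dimethoxy-4-(triisopropylsilyloxy)phenyl}methylidene]-4-methylbenzenesulfonohydrazide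
Conditions: MeOH, rt
Reagents that add atoms: none
Why: Condensation of the aldehyde with the sulfonyl hydrazide should give the (E)-tosylhydrazone, the bench-stable precursor of the aryldiazomethane.

**Step 5**
Reactants: 3 5-bromo-1-ethenyl-3-methoxy-2-(methoxymethoxy)benzene; 7 the tosylhydrazone of step 4
Product: 9 (1S,2S)-1-[5-bromo-3-methoxy-2-(methoxymethoxy)phenyl]-2-[3,5-dimethoxy-4-(triisopropylsilyloxy)phenyl]cyclopropane (trans), via aryldiazomethane 8 (not isolated)
Conditions: [Co(3,5-DitBu-Xu(2'-Naph)Phyrin)] (2 mol %), Cs2CO3, MeOH, 40 °C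
Reagents that add atoms: none
Why: The hydrazone salt loses sulfinate (Bamford–Stevens reaction) to give diazo compound 8, which the D2-symmetric chiral amidoporphyrin complex of divalent cobalt converts into a cobalt-bound benzyl radical that adds to the terminal carbon of styrene 3 and closes the ring by 3-exo radical substitution, a stepwise path that should give the trans cyclopropane with both stereocentres (1S,2S) set by the chiral pocket of the ligand.

**Step 6**
Reactants: 9 the (1S,2S)-cyclopropane methoxymethyl ether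
Product: 10 4-bromo-2-methoxy-6-[(1S,2S)-2-{3,5-dimethoxy-4-(triisopropylsilyloxy)phenyl}cyclopropyl]phenol
Conditions: ZnBr2, n-PrSH, CH2Cl2, 0 °C
Reagents that add atoms: none
Why: Lewis-acid-assisted thiolysis of the methoxymethyl acetal frees the phenol under conditions too mild to protonate the electron-rich cyclopropane or to touch the aryl silyl ether.

**Step 7**
Reactants: 10 4-bromo-2-methoxy-6-[(1S,2S)-2-{3,5-dimethoxy-4-(triisopropylsilyloxy)phenyl}cyclopropyl]phenol
Product: 12 chloro{[(2R,3R)-5-bromo-2-{3,5-dimethoxy-4-(triisopropylsilyloxy)phenyl}-7-methoxy-2,3-dihydro-1-benzofuran-3-yl]methyl}mercury (trans), via organomercury trifluoroacetate 11 (not isolated)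
Conditions: Hg(OCOCF3)2, CH2Cl2, −20 °C to rt; then saturated aqueous NaCl
Reagents that add atoms: mercury bis(trifluoroacetate), O=C(O[Hg]OC(=O)C(F)(F)F)C(F)(F)F; sodium chloride, [Na+].[Cl-]
Why: Proposed new method: the divalent mercury electrophile should attack the unsubstituted CH2 corner of the cyclopropane, and as the bond from that CH2 to the syringyl-bearing carbon lengthens, the neighbouring phenol oxygen adds to this benzylic carbon from the rear, forming O1–C2 and leaving CH2–Hg on C3, after which chloride exchange gives the isolable organomercury chloride. The closest known reaction type is the electrophilic 1,3-oxymercuration of cyclopropanes with capture by an internal hydroxyl or carbonyl oxygen, which follows the same corner-attack and inversion rules but has not been run with a phenol on a 1,2-diarylcyclopropane. The dihydrofuran ring closes in the 5-exo-tet mode, the breaking C2–CH2 bond lying outside the new ring. The new stereocentre C2 is controlled by the C3 centre of the cyclopropane: backside displacement inverts C2 of the trans cyclopropane and gives the trans 2,3-relationship, which is also the thermodynamically preferred one should the opening take on cationic character, while C3 is untouched. The step needs cleavage of CH2–C2 in preference to CH2–C3 and C2–C3 (the latter would lead to a six-membered flavan), which is secured because mercury goes to the least substituted carbon, the para-silyloxy ring stabilises positive charge at C2, and the phenol can reach only C2 through a five-membered transition state. It also needs the cyclopropane to react before the arenes, which is favoured because ring A is substituted at both ortho positions and the para position of the phenol, the open positions of the syringyl ring are flanked on both sides, and strain release drives the opening.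

**Step 8**
Reactants: 12 the organomercury chloride of step 7
Product: 15 [(2R,3S)-5-bromo-2-{3,5-dimethoxy-4-(triisopropylsilyloxy)phenyl}-7-methoxy-2,3-dihydro-1-benzofuran-3-yl]methanol (trans), via alkylmercury hydride 13 (not isolated), via hydroperoxide 14 (not isolated)
Conditions: NaBH4, O2 (sparged), DMF, 0 °C to rt
Reagents that add atoms: dioxygen, O=O
Why: Oxidative demercuration: borohydride converts the alkylmercury chloride into the hydride, whose primary alkyl radical should be captured by O2 faster than it abstracts hydrogen or rearranges, and the hydroperoxide is reduced in the flask to the alcohol, with no stereocentre involved and the aryl bromide and silyl ether inert.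

**Step 9**
Reactants: 16 3,5-dihydroxybenzaldehyde
Product: 17 3,5-bis(tert-butyldimethylsilyloxy)benzaldehyde
Conditions: TBSCl, imidazole, DMF, rt
Reagents that add atoms: tert-butylchlorodimethylsilane, CC(C)(C)[Si](C)(C)Cl
Why: Standard silylation of both phenols so that the styrene partner is compatible with the ylide and with the palladium coupling.

**Step 10**
Reactants: 17 3,5-bis(tert-butyldimethylsilyloxy)benzaldehyde
Product: 18 1-ethenyl-3,5-bis(tert-butyldimethylsilyloxy)benzene
Conditions: Ph3PCH3Br, n-BuLi, THF, 0 °C to rt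
Reagents that add atoms: methyltriphenylphosphonium bromide, C[P+](c1ccccc1)(c1ccccc1)c1ccccc1.[Br-]
Why: Wittig methylenation with the preformed salt-free ylide, which leaves the aryl silyl ethers intact.

**Step 11**
Reactants: 15 the bromo alcohol of step 8; 18 1-ethenyl-3,5-bis(tert-butyldimethylsilyloxy)benzene
Product: 19 [(2R,3S)-5-[(E)-2-{3,5-bis(tert-butyldimethylsilyloxy)phenyl}ethenyl]-2-{3,5-dimethoxy-4-(triisopropylsilyloxy)phenyl}-7-methoxy-2,3-dihydro-1-benzofuran-3-yl]methanol
Conditions: Pd(P(t-Bu)3)2 (5 mol %), Cy2NMe, 1,4-dioxane, 80 °C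
Reagents that add atoms: none
Why: Heck reaction: oxidative addition of the electron-rich aryl bromide to zerovalent palladium carrying the bulky trialkylphosphine, insertion at the terminal carbon of the styrene and syn β-hydride elimination should give the (E)-stilbene, while the amine base spares the silyl ethers and the free primary alcohol is tolerated.

**Step 12**
Reactants: 19 the tris-silyl stilbene of step 11
Product: 20 gnetucleistol F
Conditions: TBAF, AcOH, THF, 0 °C to rt
Reagents that add atoms: none
Why: Fluoride cleaves the three aryl silyl ethers, and the acetic acid buffer should keep the liberated para-hydroxyphenyl group from opening the C2–O1 bond through a quinone methide, so C2 is not epimerised.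

**Compound list**
1 | 5-bromo-2-hydroxy-3-methoxybenzaldehyde | COc1cc(Br)cc(C=O)c1O | starting material
2 | 5-bromo-3-methoxy-2-(methoxymethoxy)benzaldehyde | COCOc1c(OC)cc(Br)cc1C=O | intermediate
3 | 5-bromo-1-ethenyl-3-methoxy-2-(methoxymethoxy)benzene | C=Cc1cc(Br)cc(OC)c1OCOC | intermediate
4 | syringaldehyde (4-hydroxy-3,5-dimethoxybenzaldehyde) | COc1cc(C=O)cc(OC)c1O | starting material
5 | 3,5-dimethoxy-4-[tri(propan-2-yl)silyloxy]benzaldehyde | COc1cc(C=O)cc(OC)c1O[Si](C(C)C)(C(C)C)C(C)C | intermediate
6 | 4-methylbenzenesulfonohydrazide | Cc1ccc(S(=O)(=O)NN)cc1 | starting material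
7 | N'-[(E)-{3,5-dimethoxy-4-[tri(propan-2-yl)silyloxy]phenyl}methylidene]-4-methylbenzenesulfonohydrazide | COc1cc(/C=N/NS(=O)(=O)c2ccc(C)cc2)cc(OC)c1O[Si](C(C)C)(C(C)C)C(C)C | intermediate
8 | [4-(diazomethyl)-2,6-dimethoxyphenoxy]tri(propan-2-yl)silane | COc1cc(C=[N+]=[N-])cc(OC)c1O[Si](C(C)C)(C(C)C)C(C)C | intermediate
9 | {4-[(1S,2S)-2-[5-bromo-3-methoxy-2-(methoxymethoxy)phenyl]cyclopropyl]-2,6-dimethoxyphenoxy}tri(propan-2-yl)silane (trans) | COc1cc(Br)cc([C@H]2C[C@@H]2c2cc(OC)c(O[Si](C(C)C)(C(C)C)C(C)C)c(OC)c2)c1OCOC | intermediate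
10 | 4-bromo-2-methoxy-6-[(1S,2S)-2-{3,5-dimethoxy-4-[tri(propan-2-yl)silyloxy]phenyl}cyclopropyl]phenol (trans) | COc1cc(Br)cc([C@H]2C[C@@H]2c2cc(OC)c(O[Si](C(C)C)(C(C)C)C(C)C)c(OC)c2)c1O | intermediate
11 | {[(2R,3R)-5-bromo-2-{3,5-dimethoxy-4-[tri(propan-2-yl)silyloxy]phenyl}-7-methoxy-2,3-dihydro-1-benzofuran-3-yl]methyl}mercury trifluoroacetate (trans) | COc1cc([C@@H]2Oc3c(OC)cc(Br)cc3[C@H]2C[Hg]OC(=O)C(F)(F)F)cc(OC)c1O[Si](C(C)C)(C(C)C)C(C)C | intermediate
12 | chloro{[(2R,3R)-5-bromo-2-{3,5-dimethoxy-4-[tri(propan-2-yl)silyloxy]phenyl}-7-methoxy-2,3-dihydro-1-benzofuran-3-yl]methyl}mercury (trans) | COc1cc([C@@H]2Oc3c(OC)cc(Br)cc3[C@H]2C[Hg]Cl)cc(OC)c1O[Si](C(C)C)(C(C)C)C(C)C | intermediate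
13 | {[(2R,3R)-5-bromo-2-{3,5-dimethoxy-4-[tri(propan-2-yl)silyloxy]phenyl}-7-methoxy-2,3-dihydro-1-benzofuran-3-yl]methyl}mercury hydride (trans) | COc1cc([C@@H]2Oc3c(OC)cc(Br)cc3[C@H]2C[HgH])cc(OC)c1O[Si](C(C)C)(C(C)C)C(C)C | intermediate
14 | {4-[(2R,3S)-5-bromo-3-(hydroperoxymethyl)-7-methoxy-2,3-dihydro-1-benzofuran-2-yl]-2,6-dimethoxyphenoxy}tri(propan-2-yl)silane (trans) | COc1cc([C@@H]2Oc3c(OC)cc(Br)cc3[C@H]2COO)cc(OC)c1O[Si](C(C)C)(C(C)C)C(C)C | intermediate
15 | [(2R,3S)-5-bromo-2-{3,5-dimethoxy-4-[tri(propan-2-yl)silyloxy]phenyl}-7-methoxy-2,3-dihydro-1-benzofuran-3-yl]methanol (trans) | COc1cc([C@@H]2Oc3c(OC)cc(Br)cc3[C@H]2CO)cc(OC)c1O[Si](C(C)C)(C(C)C)C(C)C | intermediate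
16 | 3,5-dihydroxybenzaldehyde | O=Cc1cc(O)cc(O)c1 | starting material
17 | 3,5-bis[tert-butyl(dimethyl)silyloxy]benzaldehyde | O=Cc1cc(O[Si](C)(C)C(C)(C)C)cc(O[Si](C)(C)C(C)(C)C)c1 | intermediate
18 | 1-ethenyl-3,5-bis[tert-butyl(dimethyl)silyloxy]benzene | C=Cc1cc(O[Si](C)(C)C(C)(C)C)cc(O[Si](C)(C)C(C)(C)C)c1 | intermediate
19 | [(2R,3S)-5-[(E)-2-{3,5-bis[tert-butyl(dimethyl)silyloxy]phenyl}ethenyl]-2-{3,5-dimethoxy-4-[tri(propan-2-yl)silyloxy]phenyl}-7-methoxy-2,3-dihydro-1-benzofuran-3-yl]methanol (trans) | COc1cc([C@@H]2Oc3c(OC)cc(/C=C/c4cc(O[Si](C)(C)C(C)(C)C)cc(O[Si](C)(C)C(C)(C)C)c4)cc3[C@H]2CO)cc(OC)c1O[Si](C(C)C)(C(C)C)C(C)C | intermediate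
20 | gnetucleistol F, 5-[(E)-2-[(2R,3S)-2-(4-hydroxy-3,5-dimethoxyphenyl)-3-(hydroxymethyl)-7-methoxy-2,3-dihydro-1-benzofuran-5-yl]ethenyl]benzene-1,3-diol | COc1cc([C@@H]2Oc3c(OC)cc(/C=C/c4cc(O)cc(O)c4)cc3[C@H]2CO)cc(OC)c1O | target

**Step count**
Total: 12 steps. Longest linear sequence: 8 steps (1 → 2 → 3 → 9 → 10 → 12 → 15 → 19 → 20; the branch from 4 is equally long).

**Steps most likely to fail**

Step 7. Mercuration of the electron-rich syringyl ring may compete with attack on the cyclopropane. The ring may also open toward C3 or across the aryl-flanked bond with capture by trifluoroacetate instead of the phenol. The fallback uses only known chemistry and gives up the cyclopropane opening; it sets out from styrene 3 (with aldehyde 5 as partner) and returns at alcohol 15. Hydroboration of 3 with 9-BBN and oxidative work-up (NaOH, H2O2) should give 2-[5-bromo-3-methoxy-2-(methoxymethoxy)phenyl]ethan-1-ol F1. TEMPO-catalysed oxidation with NaClO2 and catalytic NaOCl in buffered MeCN should give [5-bromo-3-methoxy-2-(methoxymethoxy)phenyl]acetic acid F2. Activation with PivCl/Et3N and acylation of (R)-4-benzyl-1,3-oxazolidin-2-one in the presence of LiCl should give the imide (4R)-4-benzyl-3-{[5-bromo-3-methoxy-2-(methoxymethoxy)phenyl]acetyl}-1,3-oxazolidin-2-one F3. Its dibutylboron Z-enolate (Bu2BOTf, iPr2NEt, CH2Cl2, −78 °C) should add to aldehyde 5 in an Evans syn-aldol reaction to give the (2R,3R)-aldol adduct F4, which fixes the future C3. LiBH4 in wet THF should remove the auxiliary to give the (1R,2S)-1,3-diol F5. Aqueous HCl in THF at 40 °C should then remove the acetal and ionise the benzylic alcohol, so that the phenol closes the dihydrofuran under thermodynamic control to the trans ring, giving 15.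

Step 5. Enantiofacial discrimination may be poor with an aryldiazomethane that lacks an ortho donor group; the aryl silyl ether may be lost to methanolysis under carbonate; the carbene may dimerise to stilbene or azine. The fallback sets out from 3 and 7 and returns at 9. The two partners are joined without asymmetric induction, using the achiral tetraphenylporphyrin complex [Co(TPP)] with Cs2CO3 in 1,4-dioxane at 60 °C (aprotic, trans-selective), to give the racemic trans-cyclopropane F6. The enantiomers are separated by preparative supercritical-fluid chromatography on a polysaccharide chiral stationary phase, and the (1S,2S) antipode continues as 9.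

Step 8. Hydrogen transfer from the mercury hydride to the primary radical may outrun oxygen capture and leave a 3-methyl group, or the radical may undergo a 1,2-aryl shift. The fallback sets out from 12 and returns at 15. The radical is intercepted by a persistent nitroxide instead of O2: NaBH4 is added to 12 in DMF containing excess TEMPO, which should give the O-alkyl hydroxylamine 1-{[(2R,3S)-5-bromo-2-{3,5-dimethoxy-4-[tri(propan-2-yl)silyloxy]phenyl}-7-methoxy-2,3-dihydro-1-benzofuran-3-yl]methoxy}-2,2,6,6-tetramethylpiperidine F7. Reductive N–O cleavage with Zn in AcOH/THF/H2O should then give 15.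

**Further compounds**
F1 | step 7 | 2-[5-bromo-3-methoxy-2-(methoxymethoxy)phenyl]ethan-1-ol | COCOc1c(OC)cc(Br)cc1CCO
F2 | step 7 | [5-bromo-3-methoxy-2-(methoxymethoxy)phenyl]acetic acid | COCOc1c(OC)cc(Br)cc1CC(=O)O
F3 | step 7 | (4R)-4-benzyl-3-{[5-bromo-3-methoxy-2-(methoxymethoxy)phenyl]acetyl}-1,3-oxazolidin-2-one | COCOc1c(OC)cc(Br)cc1CC(=O)N1[C@H](Cc2ccccc2)COC1=O
F4 | step 7 | (4R)-4-benzyl-3-[(2R,3R)-2-[5-bromo-3-methoxy-2-(methoxymethoxy)phenyl]-3-{3,5-dimethoxy-4-[tri(propan-2-yl)silyloxy]phenyl}-3-hydroxypropanoyl]-1,3-oxazolidin-2-one | O=C(N1[C@H](Cc2ccccc2)COC1=O)[C@H](c1cc(Br)cc(OC)c1OCOC)[C@@H](O)c1cc(OC)c(O[Si](C(C)C)(C(C)C)C(C)C)c(OC)c1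
F5 | step 7 | (1R,2S)-2-[5-bromo-3-methoxy-2-(methoxymethoxy)phenyl]-1-{3,5-dimethoxy-4-[tri(propan-2-yl)silyloxy]phenyl}propane-1,3-diol | OC[C@H](c1cc(Br)cc(OC)c1OCOC)[C@@H](O)c1cc(OC)c(O[Si](C(C)C)(C(C)C)C(C)C)c(OC)c1
F6 | step 5 | racemic trans-{4-[2-[5-bromo-3-methoxy-2-(methoxymethoxy)phenyl]cyclopropyl]-2,6-dimethoxyphenoxy}tri(propan-2-yl)silane (1S,2S and 1R,2R in equal parts) | COc1cc(Br)cc([C@H]2C[C@@H]2c2cc(OC)c(O[Si](C(C)C)(C(C)C)C(C)C)c(OC)c2)c1OCOC.COc1cc(Br)cc([C@@H]2C[C@H]2c2cc(OC)c(O[Si](C(C)C)(C(C)C)C(C)C)c(OC)c2)c1OCOC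
F7 | step 8 | 1-{[(2R,3S)-5-bromo-2-{3,5-dimethoxy-4-[tri(propan-2-yl)silyloxy]phenyl}-7-methoxy-2,3-dihydro-1-benzofuran-3-yl]methoxy}-2,2,6,6-tetramethylpiperidine | COc1cc([C@@H]2Oc3c(OC)cc(Br)cc3[C@H]2CON2C(C)(C)CCCC2(C)C)cc(OC)c1O[Si](C(C)C)(C(C)C)C(C)C
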